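25.3% was the triple product in Tuesday's run at 120 min, barely up from 24.8% at 80.0 min, with bis adduct standing at 43.5%. That looks contradictory, since the 1.8 M of coupling partner charged was more than the 1.20 M the substrate could take up on its way to triple product, so free partner stood beside a triple product that had nearly stopped rising.

| setting | Tuesday's | flask |
|---|---|---|
| substrate | 0.40 M | 0.40 M |
| coupling partner | 1.8 M | 1.20 M |
| remark | run made earlier |  |
| time |  | 6.0 h |
Tuesday's run (percent of the substrate charged)

| time / min | bis adduct / % | triple product / % |
|---|---|---|
| 6.00 | 17.1 | 1.1 |
| 15.0 | 39.3 | 4.5 |
| 30.0 | 47.6 | 12.9 |
| 50.0 | 45.0 | 19.7 |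
| 60.0 | 43.6 | 21.8 |
| 80.0 | 43.3 | 24.8 |
| 120 | 43.5 | 25.3 |

(standard deviation of a reading: 0.5 percentage points)
- candidate steps: substrate <-> dormant form; triple product <-> isomer of the product; substrate + coupling partner -> first product + released group; coupling partner + first product -> bis adduct + released group; coupling partner + bis adduct <-> triple product + released group
- equivalents of coupling partner to substrate, everything else as given, that leave most bis adduct at 6.0 h
- the amount of bis adduct then, in percent of the substrate charged
- the amount of bis adduct with the amounts as given

I took the last coupling as reversible. I counted the missing 31.2% as isomer of the product, which gives Tuesday's run 1.03 M of released group against 0.774 M of partner left. Free partner is then no contradiction, since it stands against more released group. The result is 0.771, which I carried as the exchange quotient, c(triple product) times c(released group) over c(bis adduct) times c(coupling partner), the reaction quotient of the last coupling.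

I then held the flask, with 3.00 equivalents, to that quotient, with isomer to triple product at Tuesday's 1.23, and assumed it comes to rest within 6.0 h. The balance closes at 66.9% bis adduct, with 0.932 M of released group and 0.268 M of partner left. That is my own figure, and I put the best charge somewhat lower without reckoning it.

The forecast gave 43%, and 45% at 5 equiv, saying “I therefore read the loss as substrate diverted to the dormant form”.

The flask gave 65.5%, and 68.5% at 2.41 equiv.

    substrate ⇌ dormant form (K = 1.50, k = 0.0270 min⁻¹)
    triple product ⇌ isomer of the product (K = 0.740, k = 0.130 min⁻¹)
    substrate + coupling partner → first product + released group (k = 0.0490 M⁻¹ min⁻¹)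
    coupling partner + first product → bis adduct + released group (k = 0.140 M⁻¹ min⁻¹)
    coupling partner + bis adduct ⇌ triple product + released group (K = 0.660, k = 0.0180 M⁻¹ min⁻¹)

The flask's amounts at 6.00 h give an exchange quotient of 0.674. A further flask with 0.16 M of substrate, holding 38.2% triple product and 32.1% bis adduct, gives 0.645, both under Tuesday's 0.771. In the flask, half the turnover of the last coupling was done by 0.680 h, earlier than the 6.0 h asked. Bis adduct in the flask still rose from 54.7% at 3.00 h to 65.5% at 6.00 h, and stood at 73.0% at 60.0 h.

(All runs were generated by integration with made-up constants.)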